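Readings and results were computed for an exercise, and the scatter is random.

Counting is the easy step: the average chain length n is the monomer in chains divided by the chains begun. The task is to reckon both parts for two flasks.

| setting | ash | oak | west | north-west |
|---|---|---|---|---|
| free monomer | 2.6 M | 2.6 M | 2.6 M | 2.6 M |
| transfer agent | 0.78 M | 0.78 M | 0.780 M | 0.780 M |
| initiator | 62 mM | 280 mM | 52 mM | 200 mM |
| remark | run made earlier | run made earlier |  |  |
| time |  |  | 1.5 h | 1.5 h |

| run | time / min | monomer in chains / % |
|---|---|---|
| ash | 8.00 | 87.3 |
| ash | 12.0 | 88.2 |
| ash | 15.0 | 88.8 |
| ash | 25.0 | 88.1 |
| ash | 40.0 | 88.4 |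
| ash | 60.0 | 88.7 |
| ash | 90.0 | 87.9 |
| oak | 8.00 | 99.9 |
| oak | 12.0 | 99.5 |
| oak | 15.0 | 99.2 |
| oak | 25.0 | 99.6 |
| oak | 40.0 | 99.5 |
| oak | 60.0 | 99.3 |
| oak | 90.0 | 98.9 |

(readings scatter by 0.3 percentage points)

- the average divides the monomer in chains by the number of chains begun, living and dead together
- the earlier runs do not show the number of chains; that part of a forecast is a guess

* which of the two ends with the longer chains by the average number of monomer units in a chain (chains begun, living or dead) ("neither" if they lie within 10%) (west / north-west / neither)
* average number of monomer units in a chain (chains begun, living or dead) at the end, west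
* average number of monomer units in a chain (chains begun, living or dead) at the end, north-west

The ash readings stay level from the first one, at a mean of 88.2%, so in ash monomer stops entering chains before that first reading. This reckoning therefore takes the ends to die without successors: the transfer agent ends chains and begins none, and each initiator used begins one chain. That is a guess, since the runs show no chain count.

For the numerator, let each start remove the same fraction of the free monomer present. With x the share in chains, M the free monomer charge and N the initiator charge, the ash readings give a reach r, the natural log of the monomer charged over the monomer not in chains, per unit of N: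

r = 34.5 M⁻¹

For west this gives:

x = 1 − exp(−rN) = 83.3%

n = x·M/N = 41.7

The oak readings hold at a mean of 99.4%, and this reckoning takes that level as the ceiling C, the monomer in chains read at oak's large initiator charge: C = 2.58 M. In north-west rN is 6.89, which would carry x above the oak level, so this reckoning puts north-west at the ceiling:

n = C/N = 12.9

This reckoning therefore puts west longer than north-west, by a factor of 3.23.

The forecast parts from this reckoning in its lengths, with west longer at 20 against 8, and it says of its count: “Chains begun are a guess.”

The simulation gives west longer, at 41.2 against 13.0 for north-west.

    living end + transfer agent → dead chain (kL = 0.00800 M⁻¹ s⁻¹)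
    living end + free monomer → dead end (k = 0.00190 M⁻¹ s⁻¹)
    free monomer + initiator → living end + monomer in chains (k = 0.0710 M⁻¹ s⁻¹)
    free monomer → decomposition product (k = 1.50 × 10⁻⁵ s⁻¹)
    free monomer + living end → monomer in chains + living end, rate k5*[living end]*[free monomer] (k = 0.280 M⁻¹ s⁻¹)

North-west ends with 2.58 M in chains, beside C of 2.58 M, and 0.88% of its initiator unused, so C over the initiator used is 13.0. The neighbour flask is north-west with 0.34 M of initiator. Its free monomer, the limiting reagent there, stands at 0%, while 5.9% of the initiator remains. C over the charge gives 7.59, and C over the initiator used gives 8.06. The simulated length of that flask is 8.08.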